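**Retrosynthetic overview**
1. Target ⇐ C3 isobutyrate and 1,10-epoxide (both late) ⇐ α-methylene lactone made by Pd cyclocarbonylation of a 7-ethynyl-6-ol.
2. C6–OH and the C8 epoxy ester ⇐ one Evans–Tishchenko reduction of a β-hydroxy ketone with the epoxy aldehyde; C7 ⇐ ethynylation of the chelated dianion (new step); C8 ⇐ Cu-catalysed conjugate borylation.
3. Ten-membered (2Z,5E,9Z)-trienone ⇐ Grob-type ring expansion of a 5/7-fused 1,3-diol monomesylate; this fixes the E-1(10) and Z-4 alkenes and erases three helper stereocentres.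
4. 5/7 bicycle ⇐ RCM ⇐ vinyl addition ⇐ aldol/methylation of cyclopent-2-enone with the C1–C5 aldehyde (from methacrolein).
5. Ring order: five-membered ring (bought) → seven-membered ring (RCM) → ten-membered ring (fragmentation) → lactone (carbonylation) → oxirane.

Assumptions: germacrane numbering (C1–C15) is used for locants in the text; the ligand enantiomers named in steps 1 and 10 are taken to give the drawn sense (otherwise the antipode is used); 7–11 are drawn as one of the converging series of helper diastereomers (C1, C6 and C10 all become sp2 in step 7).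

Step 1
Reactants: 1 methacrolein; 2 1-methoxy-1-(trimethylsilyloxy)ethene (O-silyl-protected enol of methyl acetate)
Product: 3 methyl (3S)-3-hydroxy-4-methylpent-4-enoate
Conditions: Ti(OiPr)4 (2 mol %), (S)-2-amino-2'-hydroxy-1,1'-binaphthyl-derived tridentate salicylaldimine ligand (2 mol %), 3,5-di-tert-butylsalicylic acid (4 mol %), Et2O, −10 °C; then 1 M HCl, THF
Reagents that add atoms: none
Why: Catalytic enantioselective Mukaiyama aldol addition, in which the chiral titanium complex blocks one face of the enal carbonyl and sets C3 as S.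

Step 2
Reactants: 3 methyl (3S)-3-hydroxy-4-methylpent-4-enoate
Product: 4 methyl (3S)-3-[(tert-butyldimethylsilyl)oxy]-4-methylpent-4-enoate
Conditions: TBSCl, imidazole, DMF, rt
Reagents that add atoms: tert-butyldimethylsilyl chloride, CC(C)(C)[Si](C)(C)Cl
Why: Standard silyl protection of the secondary alcohol so that C3–O survives the enolate, Grignard and base steps.

Step 3
Reactants: 4 methyl (3S)-3-[(tert-butyldimethylsilyl)oxy]-4-methylpent-4-enoate
Product: 5 (3S)-3-[(tert-butyldimethylsilyl)oxy]-4-methylpent-4-enal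
Conditions: iBu2AlH (1.1 equiv), CH2Cl2, −78 °C; Rochelle salt work-up
Reagents that add atoms: none
Why: Half-reduction of the ester at −78 °C stops at the aldehyde through the stable tetrahedral aluminate.

Step 4
Reactants: 6 cyclopent-2-en-1-one; 5 (3S)-3-[(tert-butyldimethylsilyl)oxy]-4-methylpent-4-enal
Product: 8 (5R)-5-[(1S,3S)-3-[(tert-butyldimethylsilyl)oxy]-1-hydroxy-4-methylpent-4-en-1-yl]-5-methylcyclopent-2-en-1-one, via aldol adduct 7 (not isolated)
Conditions: LDA (1.05 equiv), THF, −78 °C; 5; LDA (1.2 equiv), −78 °C; MeI, −78 → −40 °C; H2O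
Reagents that add atoms: iodomethane, CI
Why: Kinetic α'-enolate aldol addition followed by Fráter–Seebach-type methylation of the lithium-chelated dianion, in which methyl enters anti to the carbinol oxygen; this gives the C1/C10 relative configuration that the later fragmentation turns into the E-alkene (both C1 series converge).

Step 5
Reactants: 8 (5R)-5-[(1S,3S)-3-[(tert-butyldimethylsilyl)oxy]-1-hydroxy-4-methylpent-4-en-1-yl]-5-methylcyclopent-2-en-1-one
Product: 9 (1R,5R)-5-[(1S,3S)-3-[(tert-butyldimethylsilyl)oxy]-1-hydroxy-4-methylpent-4-en-1-yl]-1-ethenyl-5-methylcyclopent-2-en-1-ol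
Conditions: CeCl3 (3 equiv), CH2=CHMgBr (3 equiv), THF, −78 °C; H2O
Reagents that add atoms: vinylmagnesium bromide, C=C[Mg]Br
Why: Cerium-mediated 1,2-addition of the vinyl Grignard reagent to the enone carbonyl, anti to the bulky side chain (the C6 configuration is a helper and is lost in step 7).

Step 6
Reactants: 9 (1R,5R)-5-[(1S,3S)-3-[(tert-butyldimethylsilyl)oxy]-1-hydroxy-4-methylpent-4-en-1-yl]-1-ethenyl-5-methylcyclopent-2-en-1-ol
Product: 10 (3aS,6S,8S,8aR)-6-[(tert-butyldimethylsilyl)oxy]-5,8a-dimethyl-1,3a,6,7,8,8a-hexahydroazulene-3a,8-diol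
Conditions: second-generation Grubbs catalyst (5 mol %), CH2Cl2 (5 mM), 40 °C
Reagents that add atoms: none
Why: Ring-closing metathesis of the vinyl and isopropenyl groups forms the seven-membered ring, which holds the C4=C5 bond in the cis (later Z) geometry.

Step 7
Reactants: 10 (3aS,6S,8S,8aR)-6-[(tert-butyldimethylsilyl)oxy]-5,8a-dimethyl-1,3a,6,7,8,8a-hexahydroazulene-3a,8-diol
Product: 12 (2Z,5E,8S,9Z)-8-[(tert-butyldimethylsilyl)oxy]-5,9-dimethylcyclodeca-2,5,9-trien-1-one, via mesylate 11 (not isolated)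
Conditions: MsCl, Et3N, CH2Cl2, −20 °C; then KOtBu (1.1 equiv), THF, −20 → 0 °C
Reagents that add atoms: methanesulfonyl chloride, CS(=O)(=O)Cl (its atoms are carried by 11 only and leave again as mesylate)
Why: Grob (Wharton-type) fragmentation: the tertiary alkoxide at C6 pushes out the anti-periplanar C1 mesylate while the C6–C10 ring-fusion bond breaks, so the five- and seven-membered rings merge stereospecifically into the ten-membered ring with the E C1=C10 alkene and the three helper stereocentres disappear.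

Step 8
Reactants: 12 (2Z,5E,8S,9Z)-8-[(tert-butyldimethylsilyl)oxy]-5,9-dimethylcyclodeca-2,5,9-trien-1-one
Product: 14 (2Z,4S,6E,9R)-4-[(tert-butyldimethylsilyl)oxy]-9-hydroxy-3,7-dimethylcyclodeca-2,6-dien-1-one, via boronate 13 (not isolated)
Conditions: CuCl (5 mol %), Josiphos (6 mol %, enantiomer chosen for the drawn C8 configuration), NaOtBu (10 mol %), B2pin2 (1.1 equiv), MeOH (2 equiv), THF, 0 °C; then NaBO3·4H2O, THF/H2O, rt
Reagents that add atoms: bis(pinacolato)diboron, CC1(C)OB(OC1(C)C)B1OC(C)(C)C(C)(C)O1 (boryl group of 13); sodium perborate, [Na+].[O-]OB=O (oxygen of the new hydroxyl)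
Why: Copper-catalysed enantioselective conjugate borylation attacks only the β-monosubstituted cis-enone (the β,β-disubstituted one is too hindered), the ligand sets C8 as R, and perborate oxidation replaces boron by oxygen with retention.

Step 9
Reactants: 14 (2Z,4S,6E,9R)-4-[(tert-butyldimethylsilyl)oxy]-9-hydroxy-3,7-dimethylcyclodeca-2,6-dien-1-one
Product: 15 (2Z,4S,6E,9R,10R)-4-[(tert-butyldimethylsilyl)oxy]-10-ethynyl-9-hydroxy-3,7-dimethylcyclodeca-2,6-dien-1-one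
Conditions: LDA (2.3 equiv), THF, −78 °C; TMS-EBX (1.3 equiv), Bu4NF (1.3 equiv), −78 → −40 °C; aq. NH4Cl
Reagents that add atoms: 1-[(trimethylsilyl)ethynyl]-1,2-benziodoxol-3(1H)-one (TMS-EBX), C[Si](C)(C)C#CI1OC(=O)c2ccccc12
Why: Proposed new method: α-ethynylation of a Fráter–Seebach dianion with an ethynylbenziodoxolone – the lithium alkoxide on O8 chelates the lithium enolate (O6/C7), C7 attacks the hypervalent iodine alkyne freed from TMS-EBX by fluoride on the enolate face anti to C9 (conjugate addition to the alkynyl iodane, loss of 2-iodobenzoate to a vinylidene carbene, 1,2-hydride shift), forming the C7–C11 bond and setting C7 7,8-anti; the closest known reactions are the α-alkynylation of β-keto ester and ketone enolates with EBX reagents and the anti-selective alkylation of β-hydroxy carbonyl dianions.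

Step 10
Reactants: 16 (2E)-2-methylbut-2-en-1-ol
Product: 17 [(2S,3S)-2,3-dimethyloxiran-2-yl]methanol
Conditions: Ti(OiPr)4 (5 mol %), L-(+)-diethyl tartrate (6 mol %), tBuOOH, 4 Å molecular sieves, CH2Cl2, −20 °C
Reagents that add atoms: tert-butyl hydroperoxide, CC(C)(C)OO
Why: Sharpless asymmetric epoxidation, in which the titanium tartrate complex delivers oxygen to one face of the E-allylic alcohol and sets both oxirane centres.

Step 11
Reactants: 17 [(2S,3S)-2,3-dimethyloxiran-2-yl]methanol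
Product: 18 (2R,3S)-2,3-dimethyloxirane-2-carbaldehyde
Conditions: TEMPO (10 mol %), PhI(OAc)2 (1.1 equiv), CH2Cl2, rt; used as a solution
Reagents that add atoms: none
Why: Oxoammonium (TEMPO) oxidation of the primary alcohol stops at the non-enolisable aldehyde and leaves the oxirane untouched.

Step 12
Reactants: 15 (2Z,4S,6E,9R,10R)-4-[(tert-butyldimethylsilyl)oxy]-10-ethynyl-9-hydroxy-3,7-dimethylcyclodeca-2,6-dien-1-one; 18 (2R,3S)-2,3-dimethyloxirane-2-carbaldehyde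
Product: 19 (1R,3E,6S,7Z,9R,10S)-6-[(tert-butyldimethylsilyl)oxy]-10-ethynyl-9-hydroxy-3,7-dimethylcyclodeca-3,7-dien-1-yl (2R,3S)-2,3-dimethyloxirane-2-carboxylate
Conditions: SmI2 (30 mol %), 18 (4 equiv), THF, −10 °C
Reagents that add atoms: none
Why: Evans–Tishchenko reduction: the hemiacetal of 18 on O8, bound to trivalent samarium, delivers its hydride intramolecularly to the C6 ketone, which sets C6 (1,3-anti) and at the same time leaves the epoxy acyl group on O8 and the C6 hydroxyl free.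

Step 13
Reactants: 19 (1R,3E,6S,7Z,9R,10S)-6-[(tert-butyldimethylsilyl)oxy]-10-ethynyl-9-hydroxy-3,7-dimethylcyclodeca-3,7-dien-1-yl (2R,3S)-2,3-dimethyloxirane-2-carboxylate
Product: 20 (3aR,4R,6E,9S,10Z,11aR)-9-[(tert-butyldimethylsilyl)oxy]-6,10-dimethyl-3-methylidene-2-oxo-2,3,3a,4,5,8,9,11a-octahydrocyclodeca[b]furan-4-yl (2R,3S)-2,3-dimethyloxirane-2-carboxylate
Conditions: PdI2 (5 mol %), PBu3 (10 mol %), CO (7 atm), MeCN, 75 °C
Reagents that add atoms: carbon monoxide, [C-]#[O+]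
Why: Palladium-catalysed cyclocarbonylation of the homopropargylic alcohol (alkoxycarbonyl-palladium adds across the terminal alkyne) closes the trans-fused α-methylene-γ-butyrolactone without touching C6 or C7.

Step 14
Reactants: 20 (3aR,4R,6E,9S,10Z,11aR)-9-[(tert-butyldimethylsilyl)oxy]-6,10-dimethyl-3-methylidene-2-oxo-2,3,3a,4,5,8,9,11a-octahydrocyclodeca[b]furan-4-yl (2R,3S)-2,3-dimethyloxirane-2-carboxylate
Product: 21 (1R,3S,4Z,6R,7R,8R,10R)-3-[(tert-butyldimethylsilyl)oxy]-1,10-epoxy-8-{[(2R,3S)-2,3-dimethyloxirane-2-carbonyl]oxy}germacra-4,11(13)-dien-12,6-olide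
Conditions: mCPBA (1.1 equiv), NaHCO3, CH2Cl2, −20 → 0 °C
Reagents that add atoms: 3-chloroperoxybenzoic acid, OOC(=O)c1cccc(Cl)c1
Why: Prilezhaev epoxidation picks the only electron-rich alkene (C1=C10; C4=C5 is flanked by two allylic oxygens and the silyl ether, the acrylate is electron-poor) and is expected to attack its exposed outer face, which would give the trans 1R,10R oxirane (substrate control, not certain).

Step 15
Reactants: 21 (1R,3S,4Z,6R,7R,8R,10R)-3-[(tert-butyldimethylsilyl)oxy]-1,10-epoxy-8-{[(2R,3S)-2,3-dimethyloxirane-2-carbonyl]oxy}germacra-4,11(13)-dien-12,6-olide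
Product: 22 (1R,3S,4Z,6R,7R,8R,10R)-1,10-epoxy-8-{[(2R,3S)-2,3-dimethyloxirane-2-carbonyl]oxy}-3-hydroxygermacra-4,11(13)-dien-12,6-olide
Conditions: Bu4NF, AcOH (1:1), THF, 0 °C → rt
Reagents that add atoms: none
Why: Buffered fluoride desilylation frees the C3 alcohol without opening the oxiranes or adding to the methylene lactone.

Step 16
Reactants: 22 (1R,3S,4Z,6R,7R,8R,10R)-1,10-epoxy-8-{[(2R,3S)-2,3-dimethyloxirane-2-carbonyl]oxy}-3-hydroxygermacra-4,11(13)-dien-12,6-olide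
Product: 23 (1R,3S,4Z,6R,7R,8R,10R)-1,10-epoxy-8-{[(2R,3S)-2,3-dimethyloxirane-2-carbonyl]oxy}-3-(2-methylpropanoyloxy)germacra-4,11(13)-dien-12,6-olide (CNP0117882.3)
Conditions: (iPrCO)2O, DMAP (cat.), pyridine, CH2Cl2, 0 °C
Reagents that add atoms: isobutyric anhydride, CC(C)C(=O)OC(=O)C(C)C
Why: DMAP-catalysed acylation of the only free hydroxyl gives the target with retention at C3.

**Compound list**
1 | methacrolein | C=C(C)C=O | starting material
2 | 1-methoxy-1-(trimethylsilyloxy)ethene | C=C(OC)O[Si](C)(C)C | starting material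
3 | methyl (3S)-3-hydroxy-4-methylpent-4-enoate | COC(=O)C[C@H](O)C(C)=C | intermediate
4 | methyl (3S)-3-[(tert-butyldimethylsilyl)oxy]-4-methylpent-4-enoate | COC(=O)C[C@H](O[Si](C)(C)C(C)(C)C)C(C)=C | intermediate
5 | (3S)-3-[(tert-butyldimethylsilyl)oxy]-4-methylpent-4-enal | O=CC[C@H](O[Si](C)(C)C(C)(C)C)C(C)=C | intermediate
6 | cyclopent-2-en-1-one | O=C1C=CCC1 | starting material
7 | 5-[(1S,3S)-3-[(tert-butyldimethylsilyl)oxy]-1-hydroxy-4-methylpent-4-en-1-yl]cyclopent-2-en-1-one (ring C5 epimers) | O=C1C=CCC1[C@@H](O)C[C@H](O[Si](C)(C)C(C)(C)C)C(C)=C | intermediate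
8 | (5R)-5-[(1S,3S)-3-[(tert-butyldimethylsilyl)oxy]-1-hydroxy-4-methylpent-4-en-1-yl]-5-methylcyclopent-2-en-1-one | O=C1C=CC[C@]1(C)[C@@H](O)C[C@H](O[Si](C)(C)C(C)(C)C)C(C)=C | intermediate
9 | (1R,5R)-5-[(1S,3S)-3-[(tert-butyldimethylsilyl)oxy]-1-hydroxy-4-methylpent-4-en-1-yl]-1-ethenyl-5-methylcyclopent-2-en-1-ol | C=C[C@@]1(O)C=CC[C@]1(C)[C@@H](O)C[C@H](O[Si](C)(C)C(C)(C)C)C(C)=C | intermediate
10 | (3aS,6S,8S,8aR)-6-[(tert-butyldimethylsilyl)oxy]-5,8a-dimethyl-1,3a,6,7,8,8a-hexahydroazulene-3a,8-diol | C[C@]12CC=C[C@]1(O)C=C(C)[C@@H](O[Si](C)(C)C(C)(C)C)C[C@@H]2O | intermediate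
11 | (3aS,6S,8S,8aR)-6-[(tert-butyldimethylsilyl)oxy]-3a-hydroxy-5,8a-dimethyl-1,3a,6,7,8,8a-hexahydroazulen-8-yl methanesulfonate | C[C@]12CC=C[C@]1(O)C=C(C)[C@@H](O[Si](C)(C)C(C)(C)C)C[C@@H]2OS(C)(=O)=O | intermediate
12 | (2Z,5E,8S,9Z)-8-[(tert-butyldimethylsilyl)oxy]-5,9-dimethylcyclodeca-2,5,9-trien-1-one | O=C1/C=C\C/C(C)=C/C[C@H](O[Si](C)(C)C(C)(C)C)/C(C)=C\1 | intermediate
13 | (2Z,4S,6E,9R)-4-[(tert-butyldimethylsilyl)oxy]-3,7-dimethyl-9-(4,4,5,5-tetramethyl-1,3,2-dioxaborolan-2-yl)cyclodeca-2,6-dien-1-one | O=C1C[C@H](B2OC(C)(C)C(C)(C)O2)C/C(C)=C/C[C@H](O[Si](C)(C)C(C)(C)C)/C(C)=C\1 | intermediate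
14 | (2Z,4S,6E,9R)-4-[(tert-butyldimethylsilyl)oxy]-9-hydroxy-3,7-dimethylcyclodeca-2,6-dien-1-one | O=C1C[C@H](O)C/C(C)=C/C[C@H](O[Si](C)(C)C(C)(C)C)/C(C)=C\1 | intermediate
15 | (2Z,4S,6E,9R,10R)-4-[(tert-butyldimethylsilyl)oxy]-10-ethynyl-9-hydroxy-3,7-dimethylcyclodeca-2,6-dien-1-one | O=C1[C@H](C#C)[C@H](O)C/C(C)=C/C[C@H](O[Si](C)(C)C(C)(C)C)/C(C)=C\1 | intermediate
16 | (2E)-2-methylbut-2-en-1-ol | C/C=C(\C)CO | starting material
17 | [(2S,3S)-2,3-dimethyloxiran-2-yl]methanol | OC[C@]1(C)O[C@H]1C | intermediate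
18 | (2R,3S)-2,3-dimethyloxirane-2-carbaldehyde | O=C[C@]1(C)O[C@H]1C | intermediate
19 | (1R,3E,6S,7Z,9R,10S)-6-[(tert-butyldimethylsilyl)oxy]-10-ethynyl-9-hydroxy-3,7-dimethylcyclodeca-3,7-dien-1-yl (2R,3S)-2,3-dimethyloxirane-2-carboxylate | O[C@H]1[C@H](C#C)[C@H](OC(=O)[C@]2(C)O[C@H]2C)C/C(C)=C/C[C@H](O[Si](C)(C)C(C)(C)C)/C(C)=C\1 | intermediate
20 | (3aR,4R,6E,9S,10Z,11aR)-9-[(tert-butyldimethylsilyl)oxy]-6,10-dimethyl-3-methylidene-2-oxo-2,3,3a,4,5,8,9,11a-octahydrocyclodeca[b]furan-4-yl (2R,3S)-2,3-dimethyloxirane-2-carboxylate | C=C1C(=O)O[C@@H]2/C=C(/C)[C@@H](O[Si](C)(C)C(C)(C)C)C/C=C(\C)C[C@@H](OC(=O)[C@]3(C)O[C@H]3C)[C@@H]12 | intermediate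
21 | (1R,3S,4Z,6R,7R,8R,10R)-3-[(tert-butyldimethylsilyl)oxy]-1,10-epoxy-8-{[(2R,3S)-2,3-dimethyloxirane-2-carbonyl]oxy}germacra-4,11(13)-dien-12,6-olide | C=C1C(=O)O[C@@H]2/C=C(/C)[C@@H](O[Si](C)(C)C(C)(C)C)C[C@H]3O[C@]3(C)C[C@@H](OC(=O)[C@]3(C)O[C@H]3C)[C@@H]12 | intermediate
22 | (1R,3S,4Z,6R,7R,8R,10R)-1,10-epoxy-8-{[(2R,3S)-2,3-dimethyloxirane-2-carbonyl]oxy}-3-hydroxygermacra-4,11(13)-dien-12,6-olide | C=C1C(=O)O[C@@H]2/C=C(/C)[C@@H](O)C[C@H]3O[C@]3(C)C[C@@H](OC(=O)[C@]3(C)O[C@H]3C)[C@@H]12 | intermediate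
23 | (1R,3S,4Z,6R,7R,8R,10R)-1,10-epoxy-8-{[(2R,3S)-2,3-dimethyloxirane-2-carbonyl]oxy}-3-(2-methylpropanoyloxy)germacra-4,11(13)-dien-12,6-olide (CNP0117882.3) | C=C1C(=O)O[C@@H]2/C=C(/C)[C@@H](OC(=O)C(C)C)C[C@H]3O[C@]3(C)C[C@@H](OC(=O)[C@]3(C)O[C@H]3C)[C@@H]12 | target

**Totals**
Total step count: 16. Longest linear sequence: 14 (steps 1–9 and 12–16).

**Three steps most likely to fail**

Step 9 (the proposed new ethynylation; risks are over-alkynylation, no chelated enolate in the ten-membered ring, wrong C7 epimer). The fallback uses known chemistry, sets out from 14 and comes back at 20. LDA (2.3 equiv), THF, −78 °C, then methyl bromoacetate (Fráter–Seebach alkylation) gives methyl 2-[(1R,3Z,5S,7E,10R)-5-[(tert-butyldimethylsilyl)oxy]-10-hydroxy-4,8-dimethyl-2-oxocyclodeca-3,7-dien-1-yl]acetate F2. Evans–Tishchenko reduction with 18 (SmI2 cat., THF, −10 °C) gives (1R,3E,6S,7Z,9R,10S)-6-[(tert-butyldimethylsilyl)oxy]-9-hydroxy-10-(2-methoxy-2-oxoethyl)-3,7-dimethylcyclodeca-3,7-dien-1-yl (2R,3S)-2,3-dimethyloxirane-2-carboxylate F3. PPTS, benzene, 60 °C closes the lactone with loss of methanol to (3aR,4R,6E,9S,10Z,11aR)-9-[(tert-butyldimethylsilyl)oxy]-6,10-dimethyl-2-oxo-2,3,3a,4,5,8,9,11a-octahydrocyclodeca[b]furan-4-yl (2R,3S)-2,3-dimethyloxirane-2-carboxylate F4. LiHMDS, THF, −78 °C, then dimethyl(methylidene)ammonium iodide gives the Mannich base (3aR,4R,6E,9S,10Z,11aR)-9-[(tert-butyldimethylsilyl)oxy]-3-[(dimethylamino)methyl]-6,10-dimethyl-2-oxo-2,3,3a,4,5,8,9,11a-octahydrocyclodeca[b]furan-4-yl (2R,3S)-2,3-dimethyloxirane-2-carboxylate F5. MeI, then NaHCO3, eliminates trimethylamine and gives 20.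

Step 8 (enantioselective borylation on a ten-membered cross-conjugated dienone, a substrate class not yet tested; risks are low face control and double addition). The fallback sets out from 12 and comes back at 14. Yb(OiPr)3, 3-(hydroxymethyl)-1,1'-bi-2-naphthol (whichever enantiomer leads to F1), tBuOOH, 4 Å molecular sieves, THF (catalytic asymmetric epoxidation of the cis-enone) gives (1R,3Z,5S,7E,10R)-5-[(tert-butyldimethylsilyl)oxy]-4,8-dimethyl-11-oxabicyclo[8.1.0]undeca-3,7-dien-2-one F1. SmI2 (2.2 equiv), MeOH, THF, −78 °C cleaves the α C–O bond reductively and gives 14.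

Step 14 (face selectivity of the peracid on the flexible ring). The fallback reaches the oxirane from the opposite face; it sets out from 20 and comes back at 21. NBS, THF/H2O, 0 °C gives the bromohydrin (1S,3S,4Z,6R,7R,8R,10R)-1-bromo-3-[(tert-butyldimethylsilyl)oxy]-8-{[(2R,3S)-2,3-dimethyloxirane-2-carbonyl]oxy}-10-hydroxygermacra-4,11(13)-dien-12,6-olide F6 (water opens the bromonium ion at C10 from the face the peracid avoids). K2CO3, acetone then closes the oxirane with inversion at C1 and gives 21.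

**Further compounds**
F1 | step 8 | (1R,3Z,5S,7E,10R)-5-[(tert-butyldimethylsilyl)oxy]-4,8-dimethyl-11-oxabicyclo[8.1.0]undeca-3,7-dien-2-one | O=C1[C@@H]2O[C@@H]2C/C(C)=C/C[C@H](O[Si](C)(C)C(C)(C)C)/C(C)=C\1
F2 | step 9 | methyl 2-[(1R,3Z,5S,7E,10R)-5-[(tert-butyldimethylsilyl)oxy]-10-hydroxy-4,8-dimethyl-2-oxocyclodeca-3,7-dien-1-yl]acetate | O=C1[C@H](CC(=O)OC)[C@H](O)C/C(C)=C/C[C@H](O[Si](C)(C)C(C)(C)C)/C(C)=C\1
F3 | step 9 | (1R,3E,6S,7Z,9R,10S)-6-[(tert-butyldimethylsilyl)oxy]-9-hydroxy-10-(2-methoxy-2-oxoethyl)-3,7-dimethylcyclodeca-3,7-dien-1-yl (2R,3S)-2,3-dimethyloxirane-2-carboxylate | O[C@H]1[C@H](CC(=O)OC)[C@H](OC(=O)[C@]2(C)O[C@H]2C)C/C(C)=C/C[C@H](O[Si](C)(C)C(C)(C)C)/C(C)=C\1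
F4 | step 9 | (3aR,4R,6E,9S,10Z,11aR)-9-[(tert-butyldimethylsilyl)oxy]-6,10-dimethyl-2-oxo-2,3,3a,4,5,8,9,11a-octahydrocyclodeca[b]furan-4-yl (2R,3S)-2,3-dimethyloxirane-2-carboxylate | C1C(=O)O[C@@H]2/C=C(/C)[C@@H](O[Si](C)(C)C(C)(C)C)C/C=C(\C)C[C@@H](OC(=O)[C@]3(C)O[C@H]3C)[C@@H]12
F5 | step 9 | (3aR,4R,6E,9S,10Z,11aR)-9-[(tert-butyldimethylsilyl)oxy]-3-[(dimethylamino)methyl]-6,10-dimethyl-2-oxo-2,3,3a,4,5,8,9,11a-octahydrocyclodeca[b]furan-4-yl (2R,3S)-2,3-dimethyloxirane-2-carboxylate (C3 epimers) | CN(C)CC1C(=O)O[C@@H]2/C=C(/C)[C@@H](O[Si](C)(C)C(C)(C)C)C/C=C(\C)C[C@@H](OC(=O)[C@]3(C)O[C@H]3C)[C@@H]12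
F6 | step 14 | (1S,3S,4Z,6R,7R,8R,10R)-1-bromo-3-[(tert-butyldimethylsilyl)oxy]-8-{[(2R,3S)-2,3-dimethyloxirane-2-carbonyl]oxy}-10-hydroxygermacra-4,11(13)-dien-12,6-olide | C=C1C(=O)O[C@@H]2/C=C(/C)[C@@H](O[Si](C)(C)C(C)(C)C)C[C@H](Br)[C@](C)(O)C[C@@H](OC(=O)[C@]3(C)O[C@H]3C)[C@@H]12
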